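## Analysis of the target

Compound 32 is a biflavan. Two (2S)-2-phenylchroman units, each with a methyl ether at C5 and a free hydroxyl at C7, are joined by one methylene carbon that links C8 of unit A to C6 of unit B. The only stereocentres are the two benzylic ether carbons C2, both S; they lie far apart across the diarylmethane, cannot influence each other, and must each be set under absolute control. The sensitive elements are the two phloroglucinol-type rings (easily oxidised, open to electrophiles, and prone to acid-mediated scrambling of the diarylmethane link), the two benzylic C2–O1 bonds (hydrogenolysis, ionisation) and the free phenols. The real difficulty is constitutional: the two halves are the same flavan, but one is substituted at C8 and the other at C6, and electrophilic or phenol-directed chemistry on a 5,7-dioxygenated flavan does not reliably tell these positions apart. Each benzene ring is also pentasubstituted, with three oxygens that end in three different states (methyl ether, free phenol, ring ether). The strategy rests on the benzene ring of unit A: C4a (alkyl), C5 (OMe), C6 (H), C7 (OH), C8 (CH2 bridge) and C8a (O1) form the pattern that a cyclobutenone–siloxyalkyne benzannulation assembles with every position defined. That ring can therefore be built de novo on a finished unit B, and the C8/C6 question never arises for unit A.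

## Retrosynthetic reasoning

**Phenol protection.** The last operation frees the two C7 phenols, so 32 is traced to its bis-TIPS ether 31. Aryl silyl ethers are chosen because fluoride removes them without touching the benzylic ether bonds or the diarylmethane, and because one of them is produced by the ring construction itself.

**O1–C2 bond of unit A.** The pyran ring of unit A in 31 is opened at O1–C2, which gives phenol-alcohol 30 and, one protecting group earlier, its TBS ether 29. The cut is made here because the C8a oxygen is the one oxygen the benzannulation delivers as a free hydroxyl. An SN2 closure also lets an (R)-carbinol, accessible by ketone reduction, become the (2S) centre with inversion. The forward reaction has to close a six-membered ring on a hindered phenol without ionising the benzylic carbon.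

**Benzene ring of unit A.** Compound 29 is cut at C8–C8a and C6–C7, which gives cyclobutenone 11 and siloxyalkyne 24. No other disconnection removes the regiochemical problem as completely: the bridge carbon is already attached to unit B in 24, and the polarity of the ketene–ynol ether cycloaddition places it between the new phenol and the silyl ether. The forward reaction must pass through vinylketene 25, cycloadduct 26, dienylketene 27 and dienone 28 without the ketene being lost to side reactions. Compound 11 can be used as a mixture of C4 epimers, because that carbon becomes aromatic.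

**Cyclobutenone 11.** The four-membered ring is cut at C1–C2 and C3–C4 into aldoketene 10 and methoxyacetylene 8. The ketene comes from acid 5 through acid chloride 9. This [2+2] cycloaddition places the methoxy group at C3 and the side chain at C4 directly.

**Acid 5 and alkyne 8.** Acid 5 goes back through 4 and 3 to keto ester 2 and keto acid 1; the stereocentre is set by catalytic asymmetric reduction of the aryl ketone in 2. Alkyne 8 comes from chloro acetal 6 by double elimination through acetylide 7.

**Siloxyalkyne 24.** The O–C(sp) bond is cut, which leads to ynolate 23 and, by removing the oxygen, to lithium acetylide 22. Acetylide 22 goes back by a one-carbon homologation to dibromoalkene 21 and aldehyde 20, and 20 to the allyl compound 19 by alkene cleavage. The acetylide is oxygenated as it is formed, so the alkyne terminus never has to be metallated a second time. This gives the three-carbon CH2–C≡C unit from an allyl group, which can be placed on the ring with certainty.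

**C6–C bond of unit B.** Compound 19 is the methyl ether of allylphenol 18, which is the Claisen product of allyl ether 17, made from phenol 16. The C6–C bond is made from the C5 oxygen because C6 is the only free ortho position of that oxygen. Had the C5 oxygen been methylated from the start, any C–C bond formation directed by the C7 oxygen would have had to choose between C6 and C8. Methylation after the rearrangement then installs the C5 methyl ether.

**Unit B flavan 16.** Phenol 16 comes from flavanone 13 by removal of the C4 carbonyl through carbonate 14 and quinone methide 15, and 13 from the chiral-pool flavanone 12 by silylation of the C7 hydroxyl. The C5 hydroxyl of 12 is hydrogen-bonded to the carbonyl, so the two phenols are differentiated without extra steps, and the (2S) centre is bought.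

## Alternatives that were turned down

**Alternative 1:** Both C3–C4 bonds are cut as alkenes. This leads to the bis(phosphonium) salt A1, which holds the complete diarylmethane core, and two molecules of the silyl-protected α-hydroxy aldehyde A2. In the forward step KN(SiMe3)2 forms the bis-ylide, which condenses twice with A2 to give bis-alkene A3. Hydrogenation, unmasking of the C8a oxygens and two Mitsunobu closures would follow.
- For: both stereocentres come from one chiral-pool reagent, the chemistry is two-directional, and no asymmetric catalysis is needed. On stereochemical step economy this alternative is stronger than the chosen route.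
- Against: A1 presupposes the differentiated C8/C6 diarylmethane, so the regiochemical problem is only moved into the synthesis of A1. The stereocentre of A2 is both benzylic and α to a formyl group and should epimerise under the basic ylide conditions. The 2,6-dioxygenated benzylic ylides are hindered. The alkenes of A3 must be saturated next to a C–O bond that is allylic and benzylic, in the presence of benzyl ethers. Six oxygens in three protecting classes lengthen the endgame.
- Comparison: the chosen route offers a unit A benzene ring whose substitution is fixed by bond construction, and after step 8 no epimerisable centre is exposed to base.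

**Alternative 2:** Both O1–C2 bonds are cut. The dibromo bisphenol A4 is O-allylated twice with methyl cinnamyl carbonate A5 under [Ir(cod)Cl]2 and a chiral phosphoramidite ligand to give the bis(1-phenylallyl) ether A6. Hydroboration and intramolecular alkyl–aryl coupling onto the bromides would then close both pyran rings.
- For: both stereocentres are set in one catalytic step, and a double enantioselective reaction enriches the major enantiomer further. On catalyst-controlled stereochemistry this alternative is stronger.
- Against: the unit A phenoxide of A4 is flanked by a bromine and the diarylmethane carbon, and such doubly ortho-substituted phenoxides are poor nucleophiles for branched-selective allylation. The two phenols sit in different environments, so one set of conditions must serve both. A4 again needs the regiodefined C8/C6 diarylmethane plus two site-selective brominations. Two ring closures by alkyl–aryl coupling on hindered, electron-rich aryl bromides are demanding, and the final debenzylation must spare two benzylic C2–O1 bonds.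
- Comparison: the chosen route uses reactions that are each known on close relatives, and its regiochemistry does not depend on selective functionalisation of a preformed phloroglucinol ring.

**Alternative 3:** Both C2–phenyl bonds are cut. Phenylboronic acid A8 adds to both rings of the methylene-bridged bis-chromone A7 under Pd(OCOCF3)2 (divalent palladium) and a chiral tert-butyl pyridine–oxazoline ligand to give bis-flavanone A9.
- For: asymmetric conjugate arylation of chromones is a good flavanone synthesis, the reagents are simple, and both centres are set at once. In brevity after the core it is stronger.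
- Against: A7 must first be made with the C8/C6 link, so the same regiochemical problem recurs. 5-Alkoxychromones are deactivated and hindered by the peri substituent. The flavanones in A9 can racemise by ring opening to the chalcone. Two carbonyl groups must then be removed and two benzyl ethers cleaved, four further operations on a sensitive bis-arene.
- Comparison: the chosen route has the stereocentres in non-epimerisable form at the late stage and needs only three steps after the ring construction.

Key step: step 15

Assumption: commercial natural (2S)-pinocembrin 12 is taken to be a single enantiomer, and methoxyacetylene 8, too volatile to be stocked, is prepared when needed (step 5).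

Abbreviations in names: TBSO = (tert-butyldimethylsilyl)oxy, TIPSO = (triisopropylsilyl)oxy.

## Route

### Cyclobutenone 11

Step 1
Reactants: 1 5-oxo-5-phenylpentanoic acid (4-benzoylbutyric acid)
Product: 2 methyl 5-oxo-5-phenylpentanoate
Conditions: MeOH, H2SO4 (cat.), reflux
Reagents that add atoms: methanol, CO
Why: Fischer esterification; the ester protects the carboxyl group from borane in step 2.

Step 2
Reactants: 2 methyl 5-oxo-5-phenylpentanoate
Product: 3 methyl (5R)-5-hydroxy-5-phenylpentanoate
Conditions: (S)-Me-CBS oxazaborolidine [(3aS)-1-methyl-3,3-diphenyltetrahydro-1H,3H-pyrrolo[1,2-c][1,3,2]oxazaborole] (10 mol %), BH3·SMe2, THF, −20 °C; MeOH quench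
Reagents that add atoms: none
Why: Corey–Bakshi–Shibata reduction of an aryl alkyl ketone; the (S)-catalyst–borane complex binds the ketone with phenyl as the large group and delivers hydride to the Si face, which should give the (R)-carbinol as with acetophenone. The methyl ester is not reduced by borane at this temperature.

Step 3
Reactants: 3 methyl (5R)-5-hydroxy-5-phenylpentanoate
Product: 4 methyl (5R)-5-(TBSO)-5-phenylpentanoate
Conditions: t-BuMe2SiCl, imidazole, DMF, rt
Reagents that add atoms: tert-butyldimethylsilyl chloride, CC(C)(C)[Si](C)(C)Cl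
Why: Standard silylation of a secondary alcohol; the TBS ether prevents lactonisation and survives the base, ketene chemistry and thermolysis that follow.

Step 4
Reactants: 4 methyl (5R)-5-(TBSO)-5-phenylpentanoate
Product: 5 (5R)-5-(TBSO)-5-phenylpentanoic acid
Conditions: LiOH·H2O, THF/MeOH/H2O, rt; cold 1 M HCl to pH 4
Reagents that add atoms: lithium hydroxide (source of one carboxyl oxygen), [Li+].[OH-]
Why: Saponification of a methyl ester; the secondary TBS ether is stable to aqueous LiOH, and brief cold acidification should free the acid without desilylation.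

Step 5
Reactants: 6 2-chloro-1,1-dimethoxyethane (chloroacetaldehyde dimethyl acetal)
Product: 8 methoxyacetylene (methoxyethyne), via sodium methoxyacetylide 7 (not isolated)
Conditions: NaNH2 (3 equiv), liquid NH3, −33 °C; saturated aqueous NaCl, −70 °C; distillation into a cold trap, used as a cold solution
Reagents that add atoms: none
Why: Elimination of methanol and then of hydrogen chloride from an α-chloro acetal with sodium amide is the classical preparation of 1-alkoxyalkynes; the product is held as its sodium salt until the cold quench and is distilled at once because it boils near room temperature.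

Step 6
Reactants: 5 (5R)-5-(TBSO)-5-phenylpentanoic acid; 8 methoxyacetylene (4 equiv)
Product: 11 3-methoxy-4-[(3R)-3-(TBSO)-3-phenylpropyl]cyclobut-2-en-1-one (both C4 epimers), via acid chloride 9 (not isolated), via aldoketene 10 (not isolated)
Conditions: 1-chloro-N,N,2-trimethylprop-1-en-1-amine (Ghosez reagent), CH2Cl2, 0 °C → rt; then 8, Et3N (slow addition), 0 °C → rt
Reagents that add atoms: none
Why: The Ghosez reagent gives the acid chloride without releasing HCl, so the TBS ether is safe; triethylamine then generates the aldoketene, which undergoes the known regioselective [2+2] cycloaddition with an alkoxyacetylene, its carbonyl carbon bonding to the unsubstituted alkyne carbon. Slow addition of base and excess alkyne keep the ketene concentration low and should suppress dimerisation; the new ring stereocentre is uncontrolled and irrelevant.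

### Siloxyalkyne 24

Step 7
Reactants: 12 (2S)-pinocembrin [(2S)-5,7-dihydroxy-2-phenylchroman-4-one]
Product: 13 (2S)-5-hydroxy-2-phenyl-7-(TIPSO)chroman-4-one
Conditions: i-Pr3SiCl, imidazole, DMF, 0 °C → rt
Reagents that add atoms: triisopropylsilyl chloride, CC(C)[Si](Cl)(C(C)C)C(C)C
Why: Chelation-controlled selective silylation; the C5 hydroxyl is hydrogen-bonded to the C4 carbonyl, so only the C7 hydroxyl reacts, and imidazole is too weak a base to open the flavanone.

Step 8
Reactants: 13 (2S)-5-hydroxy-2-phenyl-7-(TIPSO)chroman-4-one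
Product: 16 (2S)-2-phenyl-7-(TIPSO)chroman-5-ol, via aryl ethyl carbonate 14 (not isolated), via ortho-quinone methide 15 (not isolated)
Conditions: ClCO2Et, Et3N, THF, 0 °C; then NaBH4, H2O, 0 °C → rt
Reagents that add atoms: none
Why: Chloroformate–NaBH4 deoxygenation of an ortho-hydroxyaryl ketone: NaBH4 reduces the ketone of the C5 carbonate, the carbonate migrates to the new C4 alkoxide and is expelled to give the ortho-quinone methide, and this is reduced at C4. C2 is not involved and keeps its configuration; the C5 hydroxyl emerges free while the C7 oxygen stays silylated.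

Step 9
Reactants: 16 (2S)-2-phenyl-7-(TIPSO)chroman-5-ol
Product: 17 (2S)-5-(allyloxy)-2-phenyl-7-(TIPSO)chromane
Conditions: allyl bromide, K2CO3, acetone, reflux
Reagents that add atoms: allyl bromide, C=CCBr
Why: Williamson etherification of the only free phenol; anhydrous K2CO3 in acetone is not expected to cleave the hindered aryl TIPS ether, which is meta to the phenoxide and so cannot migrate to it.

Step 10
Reactants: 17 (2S)-5-(allyloxy)-2-phenyl-7-(TIPSO)chromane
Product: 18 (2S)-6-allyl-2-phenyl-7-(TIPSO)chroman-5-ol
Conditions: PhNEt2, 190 °C, sealed tube, argon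
Reagents that add atoms: none
Why: Aromatic Claisen rearrangement ([3,3]-sigmatropic shift, then tautomerisation); of the two ortho positions of O5, C4a is substituted, so the allyl group should be delivered to C6, the carbon that has to carry the bridge. The amine solvent keeps the medium non-acidic and prevents cyclisation of the ortho-allylphenol.

Step 11
Reactants: 18 (2S)-6-allyl-2-phenyl-7-(TIPSO)chroman-5-ol
Product: 19 (2S)-6-allyl-5-methoxy-2-phenyl-7-(TIPSO)chromane
Conditions: MeI, K2CO3, acetone, reflux
Reagents that add atoms: iodomethane, CI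
Why: O-Methylation of the phenol set free by the rearrangement; this installs the C5 methyl ether of unit B and leaves the C7 oxygen as its silyl ether.

Step 12
Reactants: 19 (2S)-6-allyl-5-methoxy-2-phenyl-7-(TIPSO)chromane
Product: 20 2-[(2S)-5-methoxy-2-phenyl-7-(TIPSO)chroman-6-yl]acetaldehyde
Conditions: OsO4 (2 mol %), NaIO4, 2,6-lutidine, 1,4-dioxane/H2O (3:1), rt
Reagents that add atoms: osmium tetroxide and sodium periodate (together the source of the aldehyde oxygen), O=[Os](=O)(=O)=O and [Na+].[O-]I(=O)(=O)=O
Why: Lemieux–Johnson cleavage of a terminal alkene to the arylacetaldehyde; ozone is avoided because of the electron-rich arene, and the enolisable aldehyde is used crude.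

Step 13
Reactants: 20 2-[(2S)-5-methoxy-2-phenyl-7-(TIPSO)chroman-6-yl]acetaldehyde
Product: 21 (2S)-6-(3,3-dibromoprop-2-en-1-yl)-5-methoxy-2-phenyl-7-(TIPSO)chromane
Conditions: CBr4, PPh3, CH2Cl2, 0 °C; then 20, 2,6-lutidine (buffer)
Reagents that add atoms: carbon tetrabromide, BrC(Br)(Br)Br
Why: Corey–Fuchs olefination; the non-basic dibromomethylene ylide adds one carbon to the enolisable aldehyde without aldol chemistry.

Step 14
Reactants: 21 (2S)-6-(3,3-dibromoprop-2-en-1-yl)-5-methoxy-2-phenyl-7-(TIPSO)chromane
Product: 24 (2S)-5-methoxy-2-phenyl-7-(TIPSO)-6-[3-(TIPSO)prop-2-yn-1-yl]chromane, via lithium acetylide 22 (not isolated), via lithium ynolate 23 (not isolated)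
Conditions: n-BuLi (2.05 equiv), THF, −78 °C; then t-BuOOLi (from t-BuOOH and LiN(SiMe3)2, THF, −78 °C), −78 → 0 °C; then i-Pr3SiOSO2CF3, −78 → 0 °C
Reagents that add atoms: tert-butyl hydroperoxide (as its lithium salt), CC(C)(C)OO; triisopropylsilyl trifluoromethanesulfonate, CC(C)[Si](OS(=O)(=O)C(F)(F)F)(C(C)C)C(C)C
Why: Second stage of the Corey–Fuchs sequence without a proton quench: bromine–lithium exchange, rearrangement to the alkyne and deprotonation by the second equivalent of n-BuLi give lithium acetylide 22 directly. Attack of 22 on the O–O bond of lithium tert-butyl peroxide gives ynolate 23, which the hard silyl triflate silylates on oxygen; oxygenation and O-silylation of lithium acetylides is the established way to 1-siloxyalkynes. Keeping n-BuLi to two equivalents at −78 °C should spare the doubly activated CH2 group and the aryl silyl ether, and the TIPS ynol ether should be stable enough to be chromatographed.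

### Union and endgame

Step 15
Reactants: 11 3-methoxy-4-[(3R)-3-(TBSO)-3-phenylpropyl]cyclobut-2-en-1-one (1.3 equiv); 24 (2S)-5-methoxy-2-phenyl-7-(TIPSO)-6-[3-(TIPSO)prop-2-yn-1-yl]chromane
Product: 29 2-[(3R)-3-(TBSO)-3-phenylpropyl]-3-methoxy-6-{[(2S)-5-methoxy-2-phenyl-7-(TIPSO)chroman-6-yl]methyl}-5-(TIPSO)phenol, via vinylketene 25 (not isolated), via vinylcyclobutenone 26 (not isolated), via dienylketene 27 (not isolated), via cyclohexadienone 28 (not isolated)
Conditions: toluene (0.3 M), 80 °C, then 110 °C, sealed tube, argon
Reagents that add atoms: none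
Why: On heating, 11 opens by four-electron conrotatory cleavage of its C1–C4 bond to vinylketene 25, the alkyl group rotating outward. The ketene carbonyl carbon is attacked by the alkyne carbon of 24 that carries the CH2 group, and the [2+2] cycloaddition gives 26 with the new C8–C8a and C6–C7 bonds. A second four-electron opening gives dienylketene 27, whose six-electron disrotatory electrocyclisation re-forms the C4a–C8a bond and closes the carbocycle as dienone 28; tautomerisation gives phenol 29. The closest known reaction type is the Danheiser benzannulation of cyclobutenones with siloxyalkynes to 2-substituted resorcinol monosilyl ethers. No stereocentre is created: the epimeric C4 of 11 becomes the aromatic C4a, and the carbinol and flavan centres are remote and untouched by neutral thermolysis. The step needs regioselective cycloaddition, which the polarisation of the ynol ether (nucleophilic at the carbon β to oxygen) and the electrophilic ketene carbon secure. It also needs the ketene to be captured faster than it dimerises or acylates the product; the electron-rich alkyne and the hindered new phenol, flanked by two carbon substituents, favour this. The three oxygens emerge differentiated as methyl ether (C5), TIPS ether (C7) and free hydroxyl (C8a).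

Step 16
Reactants: 29 2-[(3R)-3-(TBSO)-3-phenylpropyl]-3-methoxy-6-{[(2S)-5-methoxy-2-phenyl-7-(TIPSO)chroman-6-yl]methyl}-5-(TIPSO)phenol
Product: 30 2-[(3R)-3-hydroxy-3-phenylpropyl]-3-methoxy-6-{[(2S)-5-methoxy-2-phenyl-7-(TIPSO)chroman-6-yl]methyl}-5-(TIPSO)phenol
Conditions: (+)-camphor-10-sulfonic acid (0.2 equiv), MeOH/CH2Cl2 (1:1), 0 °C → rt
Reagents that add atoms: none
Why: Acid-catalysed methanolysis cleaves the alkyl TBS ether much faster than aryl TIPS ethers, which fall readily only to base or fluoride. The acid is too weak to ionise the secondary benzylic alcohol, so the (R) configuration should be kept.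

Step 17
Reactants: 30 2-[(3R)-3-hydroxy-3-phenylpropyl]-3-methoxy-6-{[(2S)-5-methoxy-2-phenyl-7-(TIPSO)chroman-6-yl]methyl}-5-(TIPSO)phenol
Product: 31 (2S)-5-methoxy-8-{[(2S)-5-methoxy-2-phenyl-7-(TIPSO)chroman-6-yl]methyl}-2-phenyl-7-(TIPSO)chromane
Conditions: PPh3, diisopropyl azodicarboxylate, THF, 0 °C → rt
Reagents that add atoms: none
Why: Intramolecular Mitsunobu etherification; the only free phenol (C8a–OH) displaces the phosphonium-activated benzylic alcohol in a 6-exo-tet SN2 closure with inversion, turning the (R)-carbinol into the (2S)-flavan. The unsubstituted phenyl group gives little carbocation character, which should limit erosion of configuration.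

Step 18
Reactants: 31 (2S)-5-methoxy-8-{[(2S)-5-methoxy-2-phenyl-7-(TIPSO)chroman-6-yl]methyl}-2-phenyl-7-(TIPSO)chromane
Product: 32 (2S)-8-{[(2S)-7-hydroxy-5-methoxy-2-phenylchroman-6-yl]methyl}-5-methoxy-2-phenylchroman-7-ol
Conditions: Bu4NF, THF, 0 °C, argon; aqueous NH4Cl
Reagents that add atoms: none
Why: Fluoride cleaves both aryl silyl ethers and no other group; exclusion of air protects the electron-rich bisphenol.

## Compound list

1 | 5-oxo-5-phenylpentanoic acid (4-benzoylbutyric acid) | O=C(O)CCCC(=O)c1ccccc1 | starting material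
2 | methyl 5-oxo-5-phenylpentanoate | COC(=O)CCCC(=O)c1ccccc1 | intermediate
3 | methyl (5R)-5-hydroxy-5-phenylpentanoate | COC(=O)CCC[C@@H](O)c1ccccc1 | intermediate
4 | methyl (5R)-5-[(tert-butyldimethylsilyl)oxy]-5-phenylpentanoate | COC(=O)CCC[C@@H](O[Si](C)(C)C(C)(C)C)c1ccccc1 | intermediate
5 | (5R)-5-[(tert-butyldimethylsilyl)oxy]-5-phenylpentanoic acid | OC(=O)CCC[C@@H](O[Si](C)(C)C(C)(C)C)c1ccccc1 | intermediate
6 | 2-chloro-1,1-dimethoxyethane (chloroacetaldehyde dimethyl acetal) | COC(CCl)OC | starting material
7 | sodium methoxyacetylide (formed in the flask) | [Na+].[C-]#COC | intermediate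
8 | methoxyacetylene (methoxyethyne) | C#COC | intermediate
9 | (5R)-5-[(tert-butyldimethylsilyl)oxy]-5-phenylpentanoyl chloride (formed in the flask) | ClC(=O)CCC[C@@H](O[Si](C)(C)C(C)(C)C)c1ccccc1 | intermediate
10 | (5R)-5-[(tert-butyldimethylsilyl)oxy]-5-phenylpent-1-en-1-one, the aldoketene (formed in the flask) | O=C=CCC[C@@H](O[Si](C)(C)C(C)(C)C)c1ccccc1 | intermediate
11 | 3-methoxy-4-[(3R)-3-[(tert-butyldimethylsilyl)oxy]-3-phenylpropyl]cyclobut-2-en-1-one (both C4 epimers) | COC1=CC(=O)C1CC[C@@H](O[Si](C)(C)C(C)(C)C)c1ccccc1 | intermediate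
12 | (2S)-pinocembrin, (2S)-5,7-dihydroxy-2-phenylchroman-4-one | Oc1cc(O)cc2c1C(=O)C[C@@H](c1ccccc1)O2 | starting material
13 | (2S)-5-hydroxy-2-phenyl-7-[(triisopropylsilyl)oxy]chroman-4-one | Oc1cc(O[Si](C(C)C)(C(C)C)C(C)C)cc2c1C(=O)C[C@@H](c1ccccc1)O2 | intermediate
14 | ethyl (2S)-4-oxo-2-phenyl-7-[(triisopropylsilyl)oxy]chroman-5-yl carbonate (formed in the flask) | CCOC(=O)Oc1cc(O[Si](C(C)C)(C(C)C)C(C)C)cc2c1C(=O)C[C@@H](c1ccccc1)O2 | intermediate
15 | (2S)-2-phenyl-7-[(triisopropylsilyl)oxy]-2,3-dihydro-5H-chromen-5-one, the ortho-quinone methide with a C4=C4a double bond (formed in the flask) | O=C1C=C(O[Si](C(C)C)(C(C)C)C(C)C)C=C2C1=CC[C@@H](c1ccccc1)O2 | intermediate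
16 | (2S)-2-phenyl-7-[(triisopropylsilyl)oxy]chroman-5-ol | Oc1cc(O[Si](C(C)C)(C(C)C)C(C)C)cc2c1CC[C@@H](c1ccccc1)O2 | intermediate
17 | (2S)-5-(allyloxy)-2-phenyl-7-[(triisopropylsilyl)oxy]chromane | C=CCOc1cc(O[Si](C(C)C)(C(C)C)C(C)C)cc2c1CC[C@@H](c1ccccc1)O2 | intermediate
18 | (2S)-6-allyl-2-phenyl-7-[(triisopropylsilyl)oxy]chroman-5-ol | C=CCc1c(O[Si](C(C)C)(C(C)C)C(C)C)cc2c(c1O)CC[C@@H](c1ccccc1)O2 | intermediate
19 | (2S)-6-allyl-5-methoxy-2-phenyl-7-[(triisopropylsilyl)oxy]chromane | C=CCc1c(O[Si](C(C)C)(C(C)C)C(C)C)cc2c(c1OC)CC[C@@H](c1ccccc1)O2 | intermediate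
20 | 2-{(2S)-5-methoxy-2-phenyl-7-[(triisopropylsilyl)oxy]chroman-6-yl}acetaldehyde | O=CCc1c(O[Si](C(C)C)(C(C)C)C(C)C)cc2c(c1OC)CC[C@@H](c1ccccc1)O2 | intermediate
21 | (2S)-6-(3,3-dibromoprop-2-en-1-yl)-5-methoxy-2-phenyl-7-[(triisopropylsilyl)oxy]chromane | BrC(Br)=CCc1c(O[Si](C(C)C)(C(C)C)C(C)C)cc2c(c1OC)CC[C@@H](c1ccccc1)O2 | intermediate
22 | lithium 3-{(2S)-5-methoxy-2-phenyl-7-[(triisopropylsilyl)oxy]chroman-6-yl}prop-1-yn-1-ide (formed in the flask) | [Li]C#CCc1c(O[Si](C(C)C)(C(C)C)C(C)C)cc2c(c1OC)CC[C@@H](c1ccccc1)O2 | intermediate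
23 | lithium 3-{(2S)-5-methoxy-2-phenyl-7-[(triisopropylsilyl)oxy]chroman-6-yl}prop-1-yn-1-olate (formed in the flask) | [Li]OC#CCc1c(O[Si](C(C)C)(C(C)C)C(C)C)cc2c(c1OC)CC[C@@H](c1ccccc1)O2 | intermediate
24 | (2S)-5-methoxy-2-phenyl-7-[(triisopropylsilyl)oxy]-6-{3-[(triisopropylsilyl)oxy]prop-2-yn-1-yl}chromane | CC(C)[Si](C(C)C)(C(C)C)OC#CCc1c(O[Si](C(C)C)(C(C)C)C(C)C)cc2c(c1OC)CC[C@@H](c1ccccc1)O2 | intermediate
25 | (7R)-7-[(tert-butyldimethylsilyl)oxy]-3-methoxy-7-phenylhepta-1,3-dien-1-one, the vinylketene, alkene geometry not specified (formed in the flask) | O=C=CC(OC)=CCC[C@@H](O[Si](C)(C)C(C)(C)C)c1ccccc1 | intermediate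
26 | 4-[(5R)-5-[(tert-butyldimethylsilyl)oxy]-1-methoxy-5-phenylpent-1-en-1-yl]-2-({(2S)-5-methoxy-2-phenyl-7-[(triisopropylsilyl)oxy]chroman-6-yl}methyl)-3-[(triisopropylsilyl)oxy]cyclobut-2-en-1-one (formed in the flask) | O=C1C(Cc2c(O[Si](C(C)C)(C(C)C)C(C)C)cc3c(c2OC)CC[C@@H](c2ccccc2)O3)=C(O[Si](C(C)C)(C(C)C)C(C)C)C1C(OC)=CCC[C@@H](O[Si](C)(C)C(C)(C)C)c1ccccc1 | intermediate
27 | (9R)-9-[(tert-butyldimethylsilyl)oxy]-5-methoxy-2-({(2S)-5-methoxy-2-phenyl-7-[(triisopropylsilyl)oxy]chroman-6-yl}methyl)-9-phenyl-3-[(triisopropylsilyl)oxy]nona-1,3,5-trien-1-one, the dienylketene (formed in the flask) | O=C=C(Cc1c(O[Si](C(C)C)(C(C)C)C(C)C)cc2c(c1OC)CC[C@@H](c1ccccc1)O2)C(O[Si](C(C)C)(C(C)C)C(C)C)=CC(OC)=CCC[C@@H](O[Si](C)(C)C(C)(C)C)c1ccccc1 | intermediate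
28 | 6-[(3R)-3-[(tert-butyldimethylsilyl)oxy]-3-phenylpropyl]-5-methoxy-2-({(2S)-5-methoxy-2-phenyl-7-[(triisopropylsilyl)oxy]chroman-6-yl}methyl)-3-[(triisopropylsilyl)oxy]cyclohexa-2,4-dien-1-one (formed in the flask) | O=C1C(Cc2c(O[Si](C(C)C)(C(C)C)C(C)C)cc3c(c2OC)CC[C@@H](c2ccccc2)O3)=C(O[Si](C(C)C)(C(C)C)C(C)C)C=C(OC)C1CC[C@@H](O[Si](C)(C)C(C)(C)C)c1ccccc1 | intermediate
29 | 2-[(3R)-3-[(tert-butyldimethylsilyl)oxy]-3-phenylpropyl]-3-methoxy-6-({(2S)-5-methoxy-2-phenyl-7-[(triisopropylsilyl)oxy]chroman-6-yl}methyl)-5-[(triisopropylsilyl)oxy]phenol | COc1cc(O[Si](C(C)C)(C(C)C)C(C)C)c(Cc2c(O[Si](C(C)C)(C(C)C)C(C)C)cc3c(c2OC)CC[C@@H](c2ccccc2)O3)c(O)c1CC[C@@H](O[Si](C)(C)C(C)(C)C)c1ccccc1 | intermediate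
30 | 2-[(3R)-3-hydroxy-3-phenylpropyl]-3-methoxy-6-({(2S)-5-methoxy-2-phenyl-7-[(triisopropylsilyl)oxy]chroman-6-yl}methyl)-5-[(triisopropylsilyl)oxy]phenol | COc1cc(O[Si](C(C)C)(C(C)C)C(C)C)c(Cc2c(O[Si](C(C)C)(C(C)C)C(C)C)cc3c(c2OC)CC[C@@H](c2ccccc2)O3)c(O)c1CC[C@@H](O)c1ccccc1 | intermediate
31 | (2S)-5-methoxy-8-({(2S)-5-methoxy-2-phenyl-7-[(triisopropylsilyl)oxy]chroman-6-yl}methyl)-2-phenyl-7-[(triisopropylsilyl)oxy]chromane | COc1cc(O[Si](C(C)C)(C(C)C)C(C)C)c(Cc2c(O[Si](C(C)C)(C(C)C)C(C)C)cc3c(c2OC)CC[C@@H](c2ccccc2)O3)c2c1CC[C@@H](c1ccccc1)O2 | intermediate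
32 | (2S)-8-{[(2S)-7-hydroxy-5-methoxy-2-phenylchroman-6-yl]methyl}-5-methoxy-2-phenylchroman-7-ol | COc1cc(O)c(Cc2c(O)cc3c(c2OC)CC[C@@H](c2ccccc2)O3)c2c1CC[C@@H](c1ccccc1)O2 | target

## Step count and least certain steps

Total: 18 steps. Longest linear sequence: 12 steps (12 → 32 through steps 7–18). The cyclobutenone branch has 5 steps from 1, plus step 5 for the alkyne.

**Step 15 (key step).** Cyclobutenone 11 is a vinylogous ester and may open more slowly than alkyl-substituted cyclobutenones. At the temperature then needed, the siloxyalkyne may isomerise by silyl shift, or the ketene may be consumed by dimerisation or by acylating the product phenol. Crowding next to the 2,6-dioxygenated benzyl group may also slow the cycloaddition.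

Fallback (sets out from 16, returns at 32): the diarylmethane is made by Friedel–Crafts benzylation instead of by ring construction. Compound 16 is formylated ortho to its free phenol (MgCl2, Et3N, paraformaldehyde, MeCN, reflux) to (2S)-5-hydroxy-2-phenyl-7-(TIPSO)chromane-6-carbaldehyde F1. Methylation (MeI, K2CO3, acetone) gives (2S)-5-methoxy-2-phenyl-7-(TIPSO)chromane-6-carbaldehyde F2, and reduction (NaBH4, THF/MeOH, 0 °C) gives [(2S)-5-methoxy-2-phenyl-7-(TIPSO)chroman-6-yl]methanol F3. A second portion of 16 is methylated to (2S)-5-methoxy-2-phenyl-7-(TIPSO)chromane F4 and desilylated (Bu4NF) to (2S)-5-methoxy-2-phenylchroman-7-ol F5. Acid-catalysed union of F3 and F5 (p-toluenesulfonic acid cat., CH2Cl2, 0 °C) should benzylate F5 ortho to its phenol and give (2S)-5-methoxy-8-{[(2S)-5-methoxy-2-phenyl-7-(TIPSO)chroman-6-yl]methyl}-2-phenylchroman-7-ol F6, and Bu4NF then gives 32. This path has to accept competition between C8 and C6 of F5 and a separation of regioisomers, which is the weakness the main route avoids.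

**Step 14.** A slight excess of n-BuLi may deprotonate the doubly activated CH2 group and isomerise the acetylide to an allene. The acetylide may also be oxygenated incompletely in the presence of the LiBr and 1-bromobutane left from its formation, or the ynolate may be silylated on carbon to a silylketene.

Fallback (sets out from 20, returns at 24): the ynolate is made by Kowalski ester homologation. Aldehyde 20 is oxidised (NaClO2, NaH2PO4, 2-methylbut-2-ene, t-BuOH/H2O) to 2-[(2S)-5-methoxy-2-phenyl-7-(TIPSO)chroman-6-yl]acetic acid F11. Esterification (Me3SiCHN2, MeOH/toluene) gives methyl 2-[(2S)-5-methoxy-2-phenyl-7-(TIPSO)chroman-6-yl]acetate F12. Addition of F12 to LiCHBr2 (from CH2Br2 and lithium 2,2,6,6-tetramethylpiperidide, −78 °C), then LiN(SiMe3)2 and n-BuLi with warming, gives ynolate 23, which i-Pr3SiOSO2CF3 silylates to 24.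

**Step 6.** The aldoketene may dimerise faster than it adds to the alkyne, the volatile alkyne may be lost, and the enol ether of 11 may hydrolyse on acidic silica.

Fallback (sets out from 5, returns at 29): the vinylketene is generated without any cyclobutenone. Acid 5 is homologated through its imidazolide (carbonyldiimidazole; KO2CCH2CO2Me, MgCl2, THF) to methyl (7R)-7-(TBSO)-3-oxo-7-phenylheptanoate F7. O-Methylation (Me2SO4, K2CO3, DMF) gives methyl (2E,7R)-7-(TBSO)-3-methoxy-7-phenylhept-2-enoate F8, and saponification (LiOH) gives (2E,7R)-7-(TBSO)-3-methoxy-7-phenylhept-2-enoic acid F9. The Ghosez reagent converts F9 into (2E,7R)-7-(TBSO)-3-methoxy-7-phenylhept-2-enoyl chloride F10. Triethylamine in the presence of 24 removes HCl across the four-carbon unit (1,4-dehydrochlorination) and gives vinylketene 25 near room temperature. Compound 25 enters the cascade of step 15 through 26, 27 and 28 on warming, and the route is rejoined at 29.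

**Step 8.** Triethylamine may open the acylated flavanone to the chalcone before reduction, with partial loss of configuration at C2. The silyl group para to the ketone may be lost in aqueous NaBH4, and the quinone methide may dimerise.

Fallback (sets out from 13, returns at 16): ionic hydrogenation replaces the quinone methide reduction. Reduction of 13 (NaBH4, THF/EtOH, 0 °C) gives (2S)-2-phenyl-7-(TIPSO)chromane-4,5-diol F13 as a mixture of C4 epimers, and Et3SiH with CF3CO2H (CH2Cl2, −20 °C) reduces the electron-rich benzylic alcohol to 16.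

## Further compounds

F1 | step 15 | (2S)-5-hydroxy-2-phenyl-7-[(triisopropylsilyl)oxy]chromane-6-carbaldehyde | O=Cc1c(O[Si](C(C)C)(C(C)C)C(C)C)cc2c(c1O)CC[C@@H](c1ccccc1)O2
F2 | step 15 | (2S)-5-methoxy-2-phenyl-7-[(triisopropylsilyl)oxy]chromane-6-carbaldehyde | O=Cc1c(O[Si](C(C)C)(C(C)C)C(C)C)cc2c(c1OC)CC[C@@H](c1ccccc1)O2
F3 | step 15 | {(2S)-5-methoxy-2-phenyl-7-[(triisopropylsilyl)oxy]chroman-6-yl}methanol | OCc1c(O[Si](C(C)C)(C(C)C)C(C)C)cc2c(c1OC)CC[C@@H](c1ccccc1)O2
F4 | step 15 | (2S)-5-methoxy-2-phenyl-7-[(triisopropylsilyl)oxy]chromane | COc1cc(O[Si](C(C)C)(C(C)C)C(C)C)cc2c1CC[C@@H](c1ccccc1)O2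
F5 | step 15 | (2S)-5-methoxy-2-phenylchroman-7-ol | COc1cc(O)cc2c1CC[C@@H](c1ccccc1)O2
F6 | step 15 | (2S)-5-methoxy-8-({(2S)-5-methoxy-2-phenyl-7-[(triisopropylsilyl)oxy]chroman-6-yl}methyl)-2-phenylchroman-7-ol | COc1cc(O)c(Cc2c(O[Si](C(C)C)(C(C)C)C(C)C)cc3c(c2OC)CC[C@@H](c2ccccc2)O3)c2c1CC[C@@H](c1ccccc1)O2
F7 | step 6 | methyl (7R)-7-[(tert-butyldimethylsilyl)oxy]-3-oxo-7-phenylheptanoate | COC(=O)CC(=O)CCC[C@@H](O[Si](C)(C)C(C)(C)C)c1ccccc1
F8 | step 6 | methyl (2E,7R)-7-[(tert-butyldimethylsilyl)oxy]-3-methoxy-7-phenylhept-2-enoate | COC(=O)/C=C(/OC)CCC[C@@H](O[Si](C)(C)C(C)(C)C)c1ccccc1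
F9 | step 6 | (2E,7R)-7-[(tert-butyldimethylsilyl)oxy]-3-methoxy-7-phenylhept-2-enoic acid | OC(=O)/C=C(/OC)CCC[C@@H](O[Si](C)(C)C(C)(C)C)c1ccccc1
F10 | step 6 | (2E,7R)-7-[(tert-butyldimethylsilyl)oxy]-3-methoxy-7-phenylhept-2-enoyl chloride | ClC(=O)/C=C(/OC)CCC[C@@H](O[Si](C)(C)C(C)(C)C)c1ccccc1
F11 | step 14 | 2-{(2S)-5-methoxy-2-phenyl-7-[(triisopropylsilyl)oxy]chroman-6-yl}acetic acid | OC(=O)Cc1c(O[Si](C(C)C)(C(C)C)C(C)C)cc2c(c1OC)CC[C@@H](c1ccccc1)O2
F12 | step 14 | methyl 2-{(2S)-5-methoxy-2-phenyl-7-[(triisopropylsilyl)oxy]chroman-6-yl}acetate | COC(=O)Cc1c(O[Si](C(C)C)(C(C)C)C(C)C)cc2c(c1OC)CC[C@@H](c1ccccc1)O2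
F13 | step 8 | (2S)-2-phenyl-7-[(triisopropylsilyl)oxy]chromane-4,5-diol (C4 epimers) | Oc1cc(O[Si](C(C)C)(C(C)C)C(C)C)cc2c1C(O)C[C@@H](c1ccccc1)O2
A1 | alternative 1 | bis(triphenylphosphonium) dibromide of the diarylmethane core, each ring bearing benzyl, methoxymethyl and methyl ethers and a (triphenylphosphonio)methyl group at the future C4a | COCOc1c(C[P+](c2ccccc2)(c2ccccc2)c2ccccc2)c(OC)cc(OCc2ccccc2)c1Cc1c(OCc2ccccc2)cc(OCOC)c(C[P+](c2ccccc2)(c2ccccc2)c2ccccc2)c1OC.[Br-].[Br-]
A2 | alternative 1 | (2S)-2-[(tert-butyldimethylsilyl)oxy]-2-phenylacetaldehyde | O=C[C@@H](O[Si](C)(C)C(C)(C)C)c1ccccc1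
A3 | alternative 1 | bis[(3R)-3-[(tert-butyldimethylsilyl)oxy]-3-phenylprop-1-en-1-yl] diarylmethane with benzyl, methoxymethyl and methyl ethers (alkene geometry mixed) | COCOc1c(C=C[C@@H](O[Si](C)(C)C(C)(C)C)c2ccccc2)c(OC)cc(OCc2ccccc2)c1Cc1c(OCc2ccccc2)cc(OCOC)c(C=C[C@@H](O[Si](C)(C)C(C)(C)C)c2ccccc2)c1OC
A4 | alternative 2 | 3-(benzyloxy)-2-{[6-(benzyloxy)-3-bromo-4-hydroxy-2-methoxyphenyl]methyl}-6-bromo-5-methoxyphenol | COc1cc(OCc2ccccc2)c(Cc2c(OCc3ccccc3)cc(O)c(Br)c2OC)c(O)c1Br
A5 | alternative 2 | methyl (E)-cinnamyl carbonate | COC(=O)OC/C=C/c1ccccc1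
A6 | alternative 2 | bis[(S)-1-phenylallyl] ether of the dibromo bisphenol | COc1cc(OCc2ccccc2)c(Cc2c(OCc3ccccc3)cc(O[C@@H](C=C)c3ccccc3)c(Br)c2OC)c(O[C@@H](C=C)c2ccccc2)c1Br
A7 | alternative 3 | 7-(benzyloxy)-8-{[7-(benzyloxy)-5-methoxy-4-oxo-4H-chromen-6-yl]methyl}-5-methoxy-4H-chromen-4-one | COc1cc(OCc2ccccc2)c(Cc2c(OCc3ccccc3)cc3c(c2OC)c(=O)cco3)c2c1c(=O)cco2
A8 | alternative 3 | phenylboronic acid | OB(O)c1ccccc1
A9 | alternative 3 | (2S)-7-(benzyloxy)-8-{[(2S)-7-(benzyloxy)-5-methoxy-4-oxo-2-phenylchroman-6-yl]methyl}-5-methoxy-2-phenylchroman-4-one | COc1cc(OCc2ccccc2)c(Cc2c(OCc3ccccc3)cc3c(c2OC)C(=O)C[C@@H](c2ccccc2)O3)c2c1C(=O)C[C@@H](c1ccccc1)O2
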